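The oxane is disconnected at C4–C5 (O1; C2 bears the acrylic acid, C5 the side chain, C1′ is its first carbon). The key step exploits two features: O1–C6–C5–C1′ is a glycidyl ether pattern, and C4 is an unsubstituted ring methylene. A sulfone-stabilised C4 carbanion opens an (R)-epoxide spanning C5–C1′ in 6-exo fashion. One operation closes the ring, sets C5 by inversion (locking the less stable 2,5-cis relationship) and frees a C1′ hydroxyl as the handle for the farnesyl unit. The precursor is an acyclic glycidyl propargyl ether carrying a γ-sulfone. The C2 alkyne later becomes the acrylic acid by hydrocarboxylation, and both sulfones leave together.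

Key step: step 4

Remark: locants O1, C2–C6 and C1′ in the text are those of the target's oxane ring, while systematic names of intermediates carry their own numbering. The target is the cis-2,5-disubstituted (2R,5R)-oxane with an all-E chain. Compounds 1, 2, 6 and 15 are taken as purchased.

Step 1
Reactants: 1 methyl 3-(benzenesulfonyl)propanoate; 2 ethynyltrimethylsilane
Product: 4 5-(benzenesulfonyl)-1-(trimethylsilyl)pent-1-yn-3-one, via lithium acetylide 3 (not isolated)
Conditions: 2, n-BuLi, THF, −78 °C; BF3·OEt2; then 1, −78 °C; aq. NH4Cl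
Reagents that add atoms: none
Why: Acylation of an alkynyllithium–BF3 reagent by an ester (Yamaguchi–Hirao ynone synthesis) should stop at the ketone because the boron-bound tetrahedral adduct collapses only on work-up, and the weakly basic alkynyl species should leave the sulfone α-protons untouched.

Step 2
Reactants: 4 5-(benzenesulfonyl)-1-(trimethylsilyl)pent-1-yn-3-one
Product: 5 (3R)-5-(benzenesulfonyl)-1-(trimethylsilyl)pent-1-yn-3-ol
Conditions: RuCl[(R,R)-TsDPEN](p-cymene) (1 mol%), i-PrOH, rt
Reagents that add atoms: none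
Why: Noyori asymmetric transfer hydrogenation of an alkynyl ketone should set the C2 carbinol as R, since the (R,R)-ligand directs hydride to the face that places the alkynyl group in the π-recognition site, and the near-neutral medium should avoid β-elimination of benzenesulfinate.

Step 3
Reactants: 5 (3R)-5-(benzenesulfonyl)-1-(trimethylsilyl)pent-1-yn-3-ol; 6 (2R)-oxiran-2-ylmethyl 3-nitrobenzenesulfonate
Product: 8 (2R)-2-({[(3R)-5-(benzenesulfonyl)-1-(trimethylsilyl)pent-1-yn-3-yl]oxy}methyl)oxirane, via sodium alkoxide 7 (not isolated)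
Conditions: NaH (1.05 equiv), THF, 0 °C; then 6, 0 °C → rt
Reagents that add atoms: none
Why: Williamson etherification in which the alkoxide should displace the nosylate at the primary carbon of 6 by direct SN2, so the epoxide carbon and the carbinol carbon both keep their configuration.

Step 4
Reactants: 8 (2R)-2-({[(3R)-5-(benzenesulfonyl)-1-(trimethylsilyl)pent-1-yn-3-yl]oxy}methyl)oxirane
Product: 11 [(3S,6R)-4-(benzenesulfonyl)-6-[(trimethylsilyl)ethynyl]oxan-3-yl]methanol (epimers at the sulfonyl carbon), via lithio sulfone 9 (not isolated), via lithium alkoxide 10 (not isolated)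
Conditions: n-BuLi (1.05 equiv), THF–DMPU, −78 → 0 °C; aq. NH4Cl
Reagents that add atoms: none
Why: n-BuLi should remove the most acidic proton (α to the sulfone, C4), and the lithio sulfone should attack the internal epoxide carbon C5 anti to its C–O bond, releasing the ring strain and forming C4–C5. The closest known reaction type is the intramolecular opening of epoxides by α-sulfonyl or α-cyano carbanions. The oxane closes in the 6-exo-tet mode. C5 is set by SN2 inversion of the (R)-epoxide carbon of 6, which together with the C2 centre from step 2 should give only the cis-2,5 series, while the C4 sulfonyl centre forms as a mixture that step 8 erases. The step needs exo attack at C5 over 7-endo attack at C1′ and sulfone metalation over propargylic deprotonation at C2; the six-membered transition state with collinear backside approach, lithium bridging O1 and the epoxide oxygen, and the large acidity gap should secure both. The slim alkynyl group at C2 can sit axial or equatorial, so the cis-configured chair transition state carries no penalty.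

Step 5
Reactants: 11 [(3S,6R)-4-(benzenesulfonyl)-6-[(trimethylsilyl)ethynyl]oxan-3-yl]methanol
Product: 12 (2R,5R)-4-(benzenesulfonyl)-5-[(phenylsulfanyl)methyl]-2-[(trimethylsilyl)ethynyl]oxane (epimers at C4)
Conditions: PhSSPh, n-Bu3P, pyridine, rt → 50 °C
Reagents that add atoms: diphenyl disulfide, c1ccccc1SSc1ccccc1
Why: Phosphine–disulfide redox condensation, in which the primary alcohol is activated as an alkoxyphosphonium ion and benzenethiolate should displace it by SN2 at C1′, away from both stereocentres.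

Step 6
Reactants: 12 (2R,5R)-4-(benzenesulfonyl)-5-[(phenylsulfanyl)methyl]-2-[(trimethylsilyl)ethynyl]oxane
Product: 14 (2R,5R)-4-(benzenesulfonyl)-5-[(benzenesulfonyl)methyl]-2-[(trimethylsilyl)ethynyl]oxane (epimers at C4), via sulfoxide 13 (not isolated)
Conditions: (NH4)6Mo7O24·4H2O (10 mol%), 30% aq. H2O2, EtOH, 0 °C → rt
Reagents that add atoms: hydrogen peroxide, OO
Why: Molybdate-catalysed peroxide oxidation should take the sulfide through the sulfoxide to the sulfone without touching the silyl alkyne or the ether.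

Step 7
Reactants: 14 (2R,5R)-4-(benzenesulfonyl)-5-[(benzenesulfonyl)methyl]-2-[(trimethylsilyl)ethynyl]oxane; 15 (2E,6E)-1-bromo-3,7,11-trimethyldodeca-2,6,10-triene
Product: 17 (2R,5R)-4-(benzenesulfonyl)-5-[(3E,7E)-1-(benzenesulfonyl)-4,8,12-trimethyltrideca-3,7,11-trien-1-yl]-2-[(trimethylsilyl)ethynyl]oxane (epimers at both sulfonyl carbons), via lithio disulfone 16 (not isolated)
Conditions: n-BuLi (1.0 equiv), THF–DMPU, −78 °C; then 15, −78 → −20 °C
Reagents that add atoms: none
Why: Sulfone-anion alkylation in which kinetic metalation should occur at the less hindered exocyclic CH2SO2Ph (C1′) and not at the ring methine, and the carbanion should displace the primary allylic bromide by SN2 without allylic transposition, so both E-alkenes of the farnesyl unit are kept.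

Step 8
Reactants: 17 (2R,5R)-4-(benzenesulfonyl)-5-[(3E,7E)-1-(benzenesulfonyl)-4,8,12-trimethyltrideca-3,7,11-trien-1-yl]-2-[(trimethylsilyl)ethynyl]oxane
Product: 19 (2R,5R)-2-ethynyl-5-[(3E,7E)-4,8,12-trimethyltrideca-3,7,11-trien-1-yl]oxane, via silyl alkyne 18 (not isolated)
Conditions: Na(Hg) (6% Na), Na2HPO4, MeOH–THF, −20 °C → rt; then K2CO3, MeOH, rt (same pot)
Reagents that add atoms: none
Why: Single-electron reductive desulfonylation should cleave both non-allylic C–SO2Ph bonds with protonation of the carbanions (neither site is allylic, so no alkene migration is expected), and methanolic carbonate should then remove the C-silyl group by protodesilylation, leaving C2 and C5 untouched.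

Step 9
Reactants: 19 (2R,5R)-2-ethynyl-5-[(3E,7E)-4,8,12-trimethyltrideca-3,7,11-trien-1-yl]oxane
Product: 20 rhopaloic acid B, 2-[(2R,5R)-5-[(3E,7E)-4,8,12-trimethyltrideca-3,7,11-trien-1-yl]oxan-2-yl]prop-2-enoic acid
Conditions: Pd(OAc)2 (5 mol%), Xantphos (10 mol%), HCO2H (2 equiv), Ac2O (20 mol%), toluene, 80 °C
Reagents that add atoms: formic acid, O=CO
Why: Branched-selective hydrocarboxylation of a terminal alkyne, in which a palladium hydride should add in the Markovnikov sense, CO released in the flask from formic acid should insert, and cleavage of the acyl palladium should give the 2-substituted acrylic acid without affecting the trisubstituted alkenes or C2.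

Compound list
1 | methyl 3-(benzenesulfonyl)propanoate | COC(=O)CCS(=O)(=O)c1ccccc1 | starting material
2 | ethynyltrimethylsilane | C#C[Si](C)(C)C | starting material
3 | lithium (trimethylsilyl)acetylide | [Li]C#C[Si](C)(C)C | intermediate (not isolated)
4 | 5-(benzenesulfonyl)-1-(trimethylsilyl)pent-1-yn-3-one | C[Si](C)(C)C#CC(=O)CCS(=O)(=O)c1ccccc1 | intermediate
5 | (3R)-5-(benzenesulfonyl)-1-(trimethylsilyl)pent-1-yn-3-ol | C[Si](C)(C)C#C[C@H](O)CCS(=O)(=O)c1ccccc1 | intermediate
6 | (2R)-oxiran-2-ylmethyl 3-nitrobenzenesulfonate ((R)-glycidyl nosylate) | O=S(=O)(OC[C@H]1CO1)c1cccc([N+](=O)[O-])c1 | starting material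
7 | sodium (3R)-5-(benzenesulfonyl)-1-(trimethylsilyl)pent-1-yn-3-olate | C[Si](C)(C)C#C[C@H]([O-])CCS(=O)(=O)c1ccccc1.[Na+] | intermediate (not isolated)
8 | (2R)-2-({[(3R)-5-(benzenesulfonyl)-1-(trimethylsilyl)pent-1-yn-3-yl]oxy}methyl)oxirane | C[Si](C)(C)C#C[C@@H](CCS(=O)(=O)c1ccccc1)OC[C@H]1CO1 | intermediate
9 | C4-lithiated sulfone of 8 (α-lithio sulfone, epimers at the lithiated carbon) | C[Si](C)(C)C#C[C@@H](CC([Li])S(=O)(=O)c1ccccc1)OC[C@H]1CO1 | intermediate (not isolated)
10 | lithium [(3S,6R)-4-(benzenesulfonyl)-6-[(trimethylsilyl)ethynyl]oxan-3-yl]methanolate | C[Si](C)(C)C#C[C@H]1CC(S(=O)(=O)c2ccccc2)[C@@H](C[O-])CO1.[Li+] | intermediate (not isolated)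
11 | [(3S,6R)-4-(benzenesulfonyl)-6-[(trimethylsilyl)ethynyl]oxan-3-yl]methanol, cis-2,5 by target locants, epimers at the sulfonyl carbon | C[Si](C)(C)C#C[C@H]1CC(S(=O)(=O)c2ccccc2)[C@@H](CO)CO1 | intermediate
12 | (2R,5R)-4-(benzenesulfonyl)-5-[(phenylsulfanyl)methyl]-2-[(trimethylsilyl)ethynyl]oxane, epimers at C4 | C[Si](C)(C)C#C[C@H]1CC(S(=O)(=O)c2ccccc2)[C@@H](CSc2ccccc2)CO1 | intermediate
13 | (2R,5R)-4-(benzenesulfonyl)-5-[(benzenesulfinyl)methyl]-2-[(trimethylsilyl)ethynyl]oxane, epimers at C4 and sulfur | C[Si](C)(C)C#C[C@H]1CC(S(=O)(=O)c2ccccc2)[C@@H](CS(=O)c2ccccc2)CO1 | intermediate (not isolated)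
14 | (2R,5R)-4-(benzenesulfonyl)-5-[(benzenesulfonyl)methyl]-2-[(trimethylsilyl)ethynyl]oxane, epimers at C4 | C[Si](C)(C)C#C[C@H]1CC(S(=O)(=O)c2ccccc2)[C@@H](CS(=O)(=O)c2ccccc2)CO1 | intermediate
15 | (2E,6E)-1-bromo-3,7,11-trimethyldodeca-2,6,10-triene ((E,E)-farnesyl bromide) | BrC/C=C(\C)CC/C=C(\C)CCC=C(C)C | starting material
16 | C1′-lithiated disulfone of 14 | C[Si](C)(C)C#C[C@H]1CC(S(=O)(=O)c2ccccc2)[C@@H](C([Li])S(=O)(=O)c2ccccc2)CO1 | intermediate (not isolated)
17 | (2R,5R)-4-(benzenesulfonyl)-5-[(3E,7E)-1-(benzenesulfonyl)-4,8,12-trimethyltrideca-3,7,11-trien-1-yl]-2-[(trimethylsilyl)ethynyl]oxane, epimers at both sulfonyl carbons | C[Si](C)(C)C#C[C@H]1CC(S(=O)(=O)c2ccccc2)[C@@H](C(C/C=C(\C)CC/C=C(\C)CCC=C(C)C)S(=O)(=O)c2ccccc2)CO1 | intermediate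
18 | trimethyl({(2R,5R)-5-[(3E,7E)-4,8,12-trimethyltrideca-3,7,11-trien-1-yl]oxan-2-yl}ethynyl)silane | C[Si](C)(C)C#C[C@H]1CC[C@@H](CC/C=C(\C)CC/C=C(\C)CCC=C(C)C)CO1 | intermediate (not isolated)
19 | (2R,5R)-2-ethynyl-5-[(3E,7E)-4,8,12-trimethyltrideca-3,7,11-trien-1-yl]oxane | C#C[C@H]1CC[C@@H](CC/C=C(\C)CC/C=C(\C)CCC=C(C)C)CO1 | intermediate
20 | rhopaloic acid B, 2-[(2R,5R)-5-[(3E,7E)-4,8,12-trimethyltrideca-3,7,11-trien-1-yl]oxan-2-yl]prop-2-enoic acid | C=C(C(=O)O)[C@H]1CC[C@@H](CC/C=C(\C)CC/C=C(\C)CCC=C(C)C)CO1 | target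

Total step count: 9
Longest linear sequence: 9 steps (from 1 and 2 to 20)

Steps most likely to fail

Step 4. The carbanion may attack the terminal epoxide carbon (7-endo opening), or closure may be slow enough for intermolecular epoxide opening to compete. The fallback replaces the epoxide by an electrophile with a single reactive carbon and keeps the same C4–C5 closure. It sets out from 8, whose epoxide is opened at the terminal carbon with 4-methoxyphenol (CsF cat., DMF, 80 °C) to give (2S)-1-{[(3R)-5-(benzenesulfonyl)-1-(trimethylsilyl)pent-1-yn-3-yl]oxy}-3-(4-methoxyphenoxy)propan-2-ol F1. Tosylation (TsCl, Et3N, DMAP, CH2Cl2) gives the secondary tosylate F2. Metalation α to the sulfone (n-BuLi, THF–DMPU, −78 → 0 °C) should then displace the tosylate with inversion in a 6-exo-tet closure to give the 4-methoxyphenyl ether F3. Oxidative removal of the aryl group with (NH4)2Ce(NO3)6 (MeCN–H2O, 0 °C) comes back to the route at 11.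

Step 9. Regiocontrol in the hydropalladation may be lost (giving the linear acid), and palladium hydride or acid may isomerise the trisubstituted alkenes. The fallback fixes the regiochemistry by a separate hydrometalation. It sets out from 19: hydrostannation catalysed by Mo(CO)3(CNt-Bu)3 (Bu3SnH, hydroquinone, THF, 55 °C) should place tin on the internal alkyne carbon next to the ether carbon and give the α-stannyl alkene F4. Iodine (CH2Cl2, 0 °C) then gives the 1-iodovinyl oxane F5. Hydroxycarbonylation (Pd(PPh3)4, CO at 1 atm, H2O, Et3N, DMF, 50 °C) comes back to the route at 20.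

Step 7. Metalation may not distinguish the two sulfone α-positions (ring methine against exocyclic methylene), and the C1′ carbanion may lose sulfinate from C4 by 1,3-elimination. The fallback removes the ring sulfone first and reverses the polarity of the coupling. It sets out from 11: buffered Na(Hg) (Na2HPO4, MeOH–THF, −20 °C) gives the sulfone-free alcohol F6, and I2, PPh3 and imidazole (CH2Cl2) give the iodide F7. Separately, 15 and PhSO2Na (DMF, rt) give farnesyl phenyl sulfone F8. Lithiated F8 (n-BuLi, THF–DMPU, −78 °C) is alkylated with F7 to give the allylic sulfone F9. Hydride desulfonylation with retention of the alkene position (PdCl2(dppp) cat., LiBHEt3, THF, 0 °C) comes back to the route at 18, which is then isolated and desilylated to 19 with K2CO3 in MeOH as in step 8.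

Further compounds
F1 | step 4 | (2S)-1-{[(3R)-5-(benzenesulfonyl)-1-(trimethylsilyl)pent-1-yn-3-yl]oxy}-3-(4-methoxyphenoxy)propan-2-ol | COc1ccc(OC[C@@H](O)CO[C@H](CCS(=O)(=O)c2ccccc2)C#C[Si](C)(C)C)cc1
F2 | step 4 | (2S)-1-{[(3R)-5-(benzenesulfonyl)-1-(trimethylsilyl)pent-1-yn-3-yl]oxy}-3-(4-methoxyphenoxy)propan-2-yl 4-methylbenzenesulfonate | COc1ccc(OC[C@@H](OS(=O)(=O)c2ccc(C)cc2)CO[C@H](CCS(=O)(=O)c2ccccc2)C#C[Si](C)(C)C)cc1
F3 | step 4 | (2R,5R)-4-(benzenesulfonyl)-5-[(4-methoxyphenoxy)methyl]-2-[(trimethylsilyl)ethynyl]oxane, epimers at C4 | C[Si](C)(C)C#C[C@H]1CC(S(=O)(=O)c2ccccc2)[C@@H](COc2ccc(OC)cc2)CO1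
F4 | step 9 | tributyl{1-[(2R,5R)-5-[(3E,7E)-4,8,12-trimethyltrideca-3,7,11-trien-1-yl]oxan-2-yl]ethenyl}stannane | CCCC[Sn](CCCC)(CCCC)C(=C)[C@H]1CC[C@@H](CC/C=C(\C)CC/C=C(\C)CCC=C(C)C)CO1
F5 | step 9 | (2R,5R)-2-(1-iodoethenyl)-5-[(3E,7E)-4,8,12-trimethyltrideca-3,7,11-trien-1-yl]oxane | C=C(I)[C@H]1CC[C@@H](CC/C=C(\C)CC/C=C(\C)CCC=C(C)C)CO1
F6 | step 7 | [(3S,6R)-6-[(trimethylsilyl)ethynyl]oxan-3-yl]methanol | C[Si](C)(C)C#C[C@H]1CC[C@@H](CO)CO1
F7 | step 7 | {[(2R,5R)-5-(iodomethyl)oxan-2-yl]ethynyl}trimethylsilane | C[Si](C)(C)C#C[C@H]1CC[C@@H](CI)CO1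
F8 | step 7 | {[(2E,6E)-3,7,11-trimethyldodeca-2,6,10-trien-1-yl]sulfonyl}benzene (farnesyl phenyl sulfone) | O=S(=O)(C/C=C(\C)CC/C=C(\C)CCC=C(C)C)c1ccccc1
F9 | step 7 | {[(2R,5S)-5-[(3E,7E)-2-(benzenesulfonyl)-4,8,12-trimethyltrideca-3,7,11-trien-1-yl]oxan-2-yl]ethynyl}trimethylsilane, epimers at the sulfonyl carbon | C[Si](C)(C)C#C[C@H]1CC[C@@H](CC(/C=C(\C)CC/C=C(\C)CCC=C(C)C)S(=O)(=O)c2ccccc2)CO1
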